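The data stem from a simulated flask from invented constants, and the scatter is random.

Per minute and per carrier charged: that was the unit I counted in, since one turnover turns one starting material into product and one salt into spent salt.

in all of them: starting material 0.20 M

| run | salt in the second phase | spent carrier | remark | volume of the second phase over the first |
|---|---|---|---|---|
| elm | 1.3 equiv | 14 mol% | run made earlier |  |
| larch | 2 equiv | 14 mol% | run made earlier |  |
| cedar | 0.90 equiv | 28 mol% | run made earlier |  |
| flask | 0.900 equiv | 14 mol% |  | 0.50 |

- elm (time / min: product / %): 2.50: 40.9; 4.00: 50.6; 6.00: 56.9; 10.0: 68.3; 20.0: 80.3; 30.0: 86.4
- larch (time / min: product / %): 2.50: 49.3; 4.00: 60.3; 6.00: 69.2; 10.0: 79.5; 20.0: 91.8; 30.0: 95.4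
- cedar (time / min: product / %): 2.50: 41.0; 8.00: 59.7; 15.0: 69.2; 20.0: 72.9; 30.0: 78.2

(each reading ± 0.3 percentage points)

- in the second phase: salt in the second phase, spent salt in the second phase; everything else is in the first
- charges count per volume of the first phase; a concentration in a rate is the amount of a species over the volume of its own phase; every rate counts per litre of the first phase
- what may be going on: spent carrier + salt in the second phase <-> fresh carrier + spent salt in the second phase; 2 spent carrier <-> resting dimer; starting material + fresh carrier -> product + spent carrier
- the earlier runs hold the two phases in the same ratio of volumes as the flask asked about

- factor on the rate of making product when 5.0% of the starting material are converted if salt in the second phase is charged twice over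
- factor on the rate when 5.0% of the starting material are converted if spent carrier is charged at 1.5 mol% instead

If the exchange keeps up, fresh carrier follows c(salt)/c(spent salt), and late in a run spent salt is nearly the product made. So I divided each late rate, in turnovers per minute, by the fraction of starting material left and by that ratio. Two runs with the same loading but different salt gave two separate readings:

elm: 0.445 /min

larch: 0.459 /min

They agreed within the scatter of the readings, so I kept their mean as the carrier pace, the turnovers per minute of one charged carrier at full starting material and equal salt and spent salt: 0.452 /min.

The cedar run, with twice the carrier and less salt than elm, parted from them:

cedar: 0.344 /min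

Its pace was lower; elm and larch had shown the division coping with a change of salt, so I suspected the count per carrier charged: some carrier was perhaps not working, held as resting dimer. The late order in carrier read as 0.607.

My reckoning for the flask put the factor for less carrier between plain proportion and this order:

0.107 to 0.258

At 5.0% conversion the flask had made 0.357 turnovers per carrier charged, fewer than one, so the late order need not hold there. For twice the salt, the salt term gave 2.06, which I took as the upper end.

The forecast gave 1.36 (1.25 to 1.5) for doubled salt, judging that “carrier is already largely activated”, and 0.16 (0.13 to 0.2) for less carrier.

The flask gave 1.49 for twice the salt, below my upper end, and 0.188 for less carrier, inside my range.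

    spent carrier + salt in the second phase ⇌ fresh carrier + spent salt in the second phase (K = 0.200, k = 79.0 /M/min)
    2 spent carrier ⇌ resting dimer, settled at all times (K = 99.0 /M)
    starting material + fresh carrier → product + spent carrier (k = 37.0 /M/min)

At the read pace, one turnover in the flask at 2.50 min took 2.19 min per carrier charged, far longer than the 2.4 s half-life of spent carrier by the forward exchange alone, while resting dimer, the resting state, held 58.4% of the catalyst. At 5.0% conversion, each carrier charged at 1.5 mol% worked 1.75 times the pace of one charged at 14 mol%, with resting dimer at 7.22% of its catalyst against 40.1%.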